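## Retrosynthetic overview

1. Target 9 ⇒ bis(methyl ether) 7 by a final double O‑demethylation. 7 ⇒ two molecules of (S)‑curcuphenol methyl ether 5 by cutting the C6–C6' biaryl bond (methoxy‑directed ortho‑lithiation, then oxidative homocoupling).
2. 5 ⇒ (S)‑3‑arylbut‑1‑ene 3 by hydroboration and B‑alkyl Suzuki coupling with 1‑bromo‑2‑methylprop‑1‑ene.
3. 3 ⇒ 2‑methoxy‑4‑methylstyrene 2 by nickel‑catalysed asymmetric hydrovinylation, which sets the benzylic stereocentre. 2 ⇒ aldehyde 1 by Wittig methylenation.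
4. No ring is formed. Both benzene rings are bought in 1, and the two rings are joined only in step 4.

## Assumptions

- The target SMILES gives no configuration for the biaryl axis, so it is not controlled. The (S,S) compound is taken as whatever atropisomer or atropisomer mixture is formed.
- The hydrovinylation ligand L* is the BINOL‑derived N,N‑bis(1‑phenylethyl)phosphoramidite, used as the antipode that gives the (S)‑alkene. This is taken here as the (Ra,Sc,Sc) form; the mirror‑image ligand is used if the rotation of 3 shows the opposite sense.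
- 2‑Methoxy‑4‑methylbenzaldehyde 1 is taken as a catalogue compound.

## Route

**Step 1**
Reactants: 1 2‑methoxy‑4‑methylbenzaldehyde
Product: 2 2‑methoxy‑4‑methylstyrene (1‑ethenyl‑2‑methoxy‑4‑methylbenzene)
Conditions: Ph3PCH3Br (1.3 equiv), KOtBu (1.25 equiv), THF, 0 °C → rt, 2 h
Reagents that add atoms: methyltriphenylphosphonium bromide, C[P+](c1ccccc1)(c1ccccc1)c1ccccc1.[Br-]
Why: Wittig methylenation of an aromatic aldehyde with the non‑stabilised ylide Ph3P=CH2 is fast and clean, the aryl methyl ether is inert, and no stereocentre is involved.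

**Step 2**
Reactants: 2 2‑methoxy‑4‑methylstyrene
Product: 3 (S)‑1‑(but‑3‑en‑2‑yl)‑2‑methoxy‑4‑methylbenzene
Conditions: [(C3H5)NiBr]2 (1 mol%), L* (2 mol%), Na[B(3,5‑(CF3)2C6H3)4] (2 mol%), ethylene (1 atm), CH2Cl2, −78 °C, 3 h
Reagents that add atoms: ethylene, C=C
Why: In this nickel‑catalysed asymmetric hydrovinylation a cationic nickel hydride adds to the styrene, ethylene inserts at the benzylic carbon and beta‑hydride elimination releases the branched alkene with no co‑product, the chiral phosphoramidite fixing the (S) configuration of the new benzylic stereocentre (ortho‑alkoxystyrenes are tolerated, and at −78 °C the product does not isomerise into conjugation).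

**Step 3**
Reactants: 3 (S)‑1‑(but‑3‑en‑2‑yl)‑2‑methoxy‑4‑methylbenzene
Product: 5 2‑methoxy‑4‑methyl‑1‑[(2S)‑6‑methylhept‑5‑en‑2‑yl]benzene ((S)‑curcuphenol methyl ether), via alkylborane 4 (not isolated)
Conditions: 9‑BBN (1.2 equiv), THF, 0 °C → rt, 4 h; then 1‑bromo‑2‑methylprop‑1‑ene (1.5 equiv), PdCl2(dppf) (3 mol%), 3 M aq NaOH (3 equiv), 65 °C, 12 h
Reagents that add atoms: 1‑bromo‑2‑methylprop‑1‑ene, CC(C)=CBr; 9‑BBN, B1C2CCCC1CCC2 (its boron stays only in 4; 5 keeps one hydrogen from it)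
Why: Anti‑Markovnikov hydroboration of the terminal alkene followed by B‑alkyl Suzuki–Miyaura coupling (oxidative addition of the vinyl bromide to zerovalent palladium, hydroxide‑assisted transfer of the primary alkyl group, reductive elimination) builds the homoprenyl chain without touching the benzylic stereocentre, which takes part in no bond made or broken.

**Step 4**
Reactants: 5 (S)‑curcuphenol methyl ether (two molecules)
Product: 7 2,2'‑dimethoxy‑6,6'‑dimethyl‑3,3'‑bis[(2S)‑6‑methylhept‑5‑en‑2‑yl]‑1,1'‑biphenyl, via aryllithium 6 (not isolated)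
Conditions: n‑BuLi (1.05 equiv), TMEDA (1.1 equiv), Et2O, 0 °C → rt, 4 h; then added to anhydrous FeCl3 (1.1 equiv), THF, −78 °C → rt
Reagents that add atoms: n‑BuLi, [Li]CCCC (its lithium is held only by 6; 7 holds no reagent atoms)
Why: In this directed ortho‑metalation the methoxy group steers n‑BuLi/TMEDA to the only free ortho position (between OMe and CH3), and oxidative homocoupling of the aryllithium by FeCl3 (trivalent iron is reduced to divalent iron) forges the tetra‑ortho‑substituted biaryl bond as it does for other 2,6‑disubstituted aryllithiums; the stereocentres are remote and untouched, and any (R,S) dimer arising from the minor enantiomer is a separable diastereomer.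

**Step 5**
Reactants: 7 2,2'‑dimethoxy‑6,6'‑dimethyl‑3,3'‑bis[(2S)‑6‑methylhept‑5‑en‑2‑yl]‑1,1'‑biphenyl
Product: 9 6,6'‑dimethyl‑3,3'‑bis[(2S)‑6‑methylhept‑5‑en‑2‑yl]‑[1,1'‑biphenyl]‑2,2'‑diol (target), via disodium bis‑phenoxide 8 (not isolated)
Conditions: NaSEt (8 equiv), degassed DMF, 140 °C, 8 h; then 1 M HCl, 0 °C
Reagents that add atoms: NaSEt, [Na+].[S-]CC (its sodium is held only by 8; 9 holds no reagent atoms)
Why: Nucleophilic (SN2) O‑demethylation by ethanethiolate at the methyl carbon of the two twisted, di‑ortho‑flanked aryl methyl ethers leaves the trisubstituted alkenes and the benzylic stereocentres untouched, and acidification of the bis‑phenoxide gives the biphenol.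

## Compound list

1 | 2‑methoxy‑4‑methylbenzaldehyde | COc1cc(C)ccc1C=O | starting material
2 | 2‑methoxy‑4‑methylstyrene (1‑ethenyl‑2‑methoxy‑4‑methylbenzene) | COc1cc(C)ccc1C=C | intermediate
3 | (S)‑1‑(but‑3‑en‑2‑yl)‑2‑methoxy‑4‑methylbenzene | COc1cc(C)ccc1[C@@H](C)C=C | intermediate
4 | 9‑[(3S)‑3‑(2‑methoxy‑4‑methylphenyl)butyl]‑9‑borabicyclo[3.3.1]nonane | COc1cc(C)ccc1[C@@H](C)CCB1C2CCCC1CCC2 | intermediate (not isolated)
5 | 2‑methoxy‑4‑methyl‑1‑[(2S)‑6‑methylhept‑5‑en‑2‑yl]benzene ((S)‑curcuphenol methyl ether) | COc1cc(C)ccc1[C@@H](C)CCC=C(C)C | intermediate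
6 | {2‑methoxy‑6‑methyl‑3‑[(2S)‑6‑methylhept‑5‑en‑2‑yl]phenyl}lithium | COc1c([Li])c(C)ccc1[C@@H](C)CCC=C(C)C | intermediate (not isolated)
7 | 2,2'‑dimethoxy‑6,6'‑dimethyl‑3,3'‑bis[(2S)‑6‑methylhept‑5‑en‑2‑yl]‑1,1'‑biphenyl | COc1c(-c2c(C)ccc([C@@H](C)CCC=C(C)C)c2OC)c(C)ccc1[C@@H](C)CCC=C(C)C | intermediate
8 | disodium 6,6'‑dimethyl‑3,3'‑bis[(2S)‑6‑methylhept‑5‑en‑2‑yl]‑[1,1'‑biphenyl]‑2,2'‑diolate | [Na+].[Na+].CC(C)=CCC[C@H](C)c1ccc(C)c(-c2c(C)ccc([C@@H](C)CCC=C(C)C)c2[O-])c1[O-] | intermediate (not isolated)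
9 | 6,6'‑dimethyl‑3,3'‑bis[(2S)‑6‑methylhept‑5‑en‑2‑yl]‑[1,1'‑biphenyl]‑2,2'‑diol | CC(C)=CCC[C@H](C)c1ccc(C)c(-c2c(C)ccc([C@@H](C)CCC=C(C)C)c2O)c1O | target

## Step count and risk

Total steps: 5. Longest linear sequence: 5 (fully linear; monomer 5 is used twice in step 4).

**Step 4 (most at risk).** The oxidative homocoupling must form a tetra‑ortho‑substituted biaryl, and butyl/aryl scrambling or incomplete lithiation can cut the yield. The fallback sets out from 5 and comes back at 7. 5 is lithiated as before to 6 in two portions. One portion is quenched with I2 (THF, −78 °C) to give the aryl iodide 3‑iodo‑2‑methoxy‑4‑methyl‑1‑[(2S)‑6‑methylhept‑5‑en‑2‑yl]benzene F1. The other portion is transmetalated with ZnCl2 (THF, 0 °C) to the arylzinc chloride chlorido{2‑methoxy‑6‑methyl‑3‑[(2S)‑6‑methylhept‑5‑en‑2‑yl]phenyl}zinc F2, which is not isolated. Negishi cross‑coupling of F1 with F2 (Pd2(dba)3, RuPhos [2‑dicyclohexylphosphino‑2',6'‑diisopropoxybiphenyl], THF/NMP, 70–100 °C) then gives 7; this ligand system is made for tetra‑ortho‑substituted biaryls.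

**Step 2.** The enantioselectivity and the sense of induction with an ortho‑methoxy styrene are not guaranteed, and the catalyst is sensitive. The fallback sets out from 2 and comes back at 3. Copper‑hydride‑catalysed Markovnikov hydroboration of 2 (CuCl, NaOtBu, the DTBM‑SEGPHOS antipode that gives the (R) product, HBpin, toluene, rt) gives the benzylic boronic ester 2‑[(1R)‑1‑(2‑methoxy‑4‑methylphenyl)ethyl]‑4,4,5,5‑tetramethyl‑1,3,2‑dioxaborolane F3. A Zweifel olefination follows. CH2=CHMgBr (THF) gives the ate complex bromomagnesium ethenyl[(1R)‑1‑(2‑methoxy‑4‑methylphenyl)ethyl](pinacolato)borate F4, which is not isolated. I2 (−78 °C) triggers a stereoretentive 1,2‑shift to the beta‑iodo boronic ester 2‑[(3S)‑1‑iodo‑3‑(2‑methoxy‑4‑methylphenyl)butan‑2‑yl]‑4,4,5,5‑tetramethyl‑1,3,2‑dioxaborolane F5, which is not isolated. NaOMe/MeOH then eliminates boron and iodine to give 3.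

**Step 5.** Double demethylation of the hindered bis‑ether at 140 °C may stall at the mono‑ether or erode material. The fallback sets out from 5 and comes back at 9, moving the demethylation to the monomer and using a MOM group as the director. 5 is demethylated (NaSEt, DMF, 140 °C) to sodium 5‑methyl‑2‑[(2S)‑6‑methylhept‑5‑en‑2‑yl]phenolate F6, which is not isolated, and acidified to (S)‑curcuphenol F7. MOMCl/i‑Pr2NEt (CH2Cl2, 0 °C → rt) gives the MOM ether 2‑(methoxymethoxy)‑4‑methyl‑1‑[(2S)‑6‑methylhept‑5‑en‑2‑yl]benzene F8. n‑BuLi (THF, 0 °C) gives the aryllithium {2‑(methoxymethoxy)‑6‑methyl‑3‑[(2S)‑6‑methylhept‑5‑en‑2‑yl]phenyl}lithium F9, which is not isolated. FeCl3 (THF, −78 °C → rt) couples it to the bis‑MOM biaryl 2,2'‑bis(methoxymethoxy)‑6,6'‑dimethyl‑3,3'‑bis[(2S)‑6‑methylhept‑5‑en‑2‑yl]‑1,1'‑biphenyl F10. Mild acid (HCl, MeOH, rt) then releases 9.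

## Further compounds

F1 | step 4 | 3‑iodo‑2‑methoxy‑4‑methyl‑1‑[(2S)‑6‑methylhept‑5‑en‑2‑yl]benzene | COc1c(I)c(C)ccc1[C@@H](C)CCC=C(C)C
F2 | step 4 | chlorido{2‑methoxy‑6‑methyl‑3‑[(2S)‑6‑methylhept‑5‑en‑2‑yl]phenyl}zinc | COc1c([Zn]Cl)c(C)ccc1[C@@H](C)CCC=C(C)C
F3 | step 2 | 2‑[(1R)‑1‑(2‑methoxy‑4‑methylphenyl)ethyl]‑4,4,5,5‑tetramethyl‑1,3,2‑dioxaborolane | COc1cc(C)ccc1[C@@H](C)B1OC(C)(C)C(C)(C)O1
F4 | step 2 | bromomagnesium ethenyl[(1R)‑1‑(2‑methoxy‑4‑methylphenyl)ethyl](pinacolato)borate | Br[Mg+].COc1cc(C)ccc1[C@@H](C)[B-]1(C=C)OC(C)(C)C(C)(C)O1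
F5 | step 2 | 2‑[(3S)‑1‑iodo‑3‑(2‑methoxy‑4‑methylphenyl)butan‑2‑yl]‑4,4,5,5‑tetramethyl‑1,3,2‑dioxaborolane (mixture at C2) | COc1cc(C)ccc1[C@@H](C)C(CI)B1OC(C)(C)C(C)(C)O1
F6 | step 5 | sodium 5‑methyl‑2‑[(2S)‑6‑methylhept‑5‑en‑2‑yl]phenolate | [Na+].CC(C)=CCC[C@H](C)c1ccc(C)cc1[O-]
F7 | step 5 | (S)‑curcuphenol, 5‑methyl‑2‑[(2S)‑6‑methylhept‑5‑en‑2‑yl]phenol | CC(C)=CCC[C@H](C)c1ccc(C)cc1O
F8 | step 5 | 2‑(methoxymethoxy)‑4‑methyl‑1‑[(2S)‑6‑methylhept‑5‑en‑2‑yl]benzene | COCOc1cc(C)ccc1[C@@H](C)CCC=C(C)C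
F9 | step 5 | {2‑(methoxymethoxy)‑6‑methyl‑3‑[(2S)‑6‑methylhept‑5‑en‑2‑yl]phenyl}lithium | COCOc1c([Li])c(C)ccc1[C@@H](C)CCC=C(C)C
F10 | step 5 | 2,2'‑bis(methoxymethoxy)‑6,6'‑dimethyl‑3,3'‑bis[(2S)‑6‑methylhept‑5‑en‑2‑yl]‑1,1'‑biphenyl | COCOc1c(-c2c(C)ccc([C@@H](C)CCC=C(C)C)c2OCOC)c(C)ccc1[C@@H](C)CCC=C(C)C
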